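**Plan**

1. Numbering: ring A (cyclopentanone) is C1(Et)–C2(=O)–C3(Me)–C4–C5, ring B (cyclohexene) is C4–C5–C6(Me)=C7–C8(Et, styryl)–C9(Et, CO2H). The enabling feature is that the ring-A carbonyl carbon C2 lies between C1 and C3 and the ring fusion is C4–C5, so ring A is the sum of alkyne C3≡C4, alkene C5=C1 and CO, with C9–C8–C7=C6 as a four-atom tether.
2. Retrosynthetic cuts, in order: ester C–O; C3–H/C4–H (enone reduction); C4–C5, C1–C2 and C2–C3 together (Pauson–Khand) to an acyclic dienyne; C8–C9 (Ireland–Claisen, which also releases the styryl double bond); acyl C–O; C8–C7 (Suzuki–Miyaura); C6–C5 (Negishi).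
3. Forward: the chain is joined C6–C5, then C8–C7, esterified, and C8–C9 is forged by the Claisen rearrangement. Rings B and A then arise together in one carbonylative step, leaving only reduction, equilibration and deprotection.
4. Stereochemistry: one carbinol centre comes from catalytic asymmetric alkynylation of benzaldehyde and is relayed to C8 and C9 through the chair Claisen transition state. Alkene geometries come from bromoboration, anti-hydroalumination/iodination and stereoretentive couplings; ketene acetal geometry from kinetic enolization. C1 and C5 come from the (E)-alkene and the tether in the key step, C4 from dissolving-metal protonation (trans fusion), C3 from equilibration.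

Key step: step 10

Remark: but-1-yne, propyne and pent-3-ynoic acid are taken as purchasable; indene locants in the names map as 1/2/3/3a/7a/7/6/5/4 = C1/C2/C3/C4/C5/C6/C7/C8/C9.

**Route**

Step 1
Reactants: 1 propyne
Product: 3 (Z)-2-(2-bromoprop-1-en-1-yl)-4,4,5,5-tetramethyl-1,3,2-dioxaborolane, via (Z)-(2-bromoprop-1-enyl)dibromoborane 2 (not isolated)
Conditions: BBr3, CH2Cl2, −78 °C → rt; then pinacol, −78 °C → rt
Reagents that add atoms: boron tribromide BrB(Br)Br; pinacol CC(C)(O)C(C)(C)O
Why: Alkyne bromoboration adds BBr3 syn across the terminal alkyne with boron on the terminal carbon, so bromine and boron end up cis, and pinacol exchange gives the stable (Z)-alkenylboronate carrying C6 (C–Br) and C7 (C–B).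

Step 2
Reactants: 4 but-1-yne; 3 (Z)-2-(2-bromoprop-1-en-1-yl)-4,4,5,5-tetramethyl-1,3,2-dioxaborolane
Product: 7 4,4,5,5-tetramethyl-2-[(1Z,3E)-2-methylhexa-1,3-dien-1-yl]-1,3,2-dioxaborolane, via (E)-but-1-enylzirconocene chloride 5 (not isolated), via (E)-but-1-enylzinc bromide 6 (not isolated)
Conditions: Cp2Zr(H)Cl, THF, rt; then 3, ZnBr2, Pd(t-Bu3P)2 (cat.), THF, rt
Reagents that add atoms: none
Why: Syn hydrozirconation of 4 gives the (E)-alkenylmetal (future C5=C1), which after transmetalation to zinc undergoes Negishi coupling at the C–Br bond with retention while the pinacol boronate stays inert, fixing the (1Z,3E) geometry of the C7=C6–C5=C1 diene.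

Step 3
Reactants: 8 benzaldehyde; 4 but-1-yne
Product: 10 (R)-1-phenylpent-2-yn-1-ol, via ethyl(but-1-ynyl)zinc 9 (not isolated)
Conditions: Et2Zn, HMPA, CH2Cl2, rt; (S)-BINOL (cat.; the antipode assigned to the R alcohol in this system), Ti(OiPr)4; then 8, rt
Reagents that add atoms: none
Why: Catalytic asymmetric alkynylzinc addition to an aromatic aldehyde, in which the BINOL–titanium Lewis acid selects the aldehyde face; the R carbinol set here is the only external source of chirality and is later relayed to C8 and C9.

Step 4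
Reactants: 10 (R)-1-phenylpent-2-yn-1-ol
Product: 12 (1S,2Z)-3-iodo-1-phenylpent-2-en-1-ol, via cyclic sodium alkenylalanate 11 (not isolated)
Conditions: NaAlH2(OCH2CH2OMe)2, THF, 0 °C → rt; then I2, THF, −78 °C
Reagents that add atoms: iodine II
Why: Hydroxyl-directed anti-hydroalumination of the propargylic alcohol gives a five-membered alkenylalanate with aluminium on the distal carbon, and iodinolysis with retention puts iodine on the future C8 cis to the carbinol carbon; the stereocentre is untouched (its descriptor becomes S only because the priorities change).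

Step 5
Reactants: 12 (1S,2Z)-3-iodo-1-phenylpent-2-en-1-ol; 7 4,4,5,5-tetramethyl-2-[(1Z,3E)-2-methylhexa-1,3-dien-1-yl]-1,3,2-dioxaborolane
Product: 13 (1S,2Z,4Z,6E)-3-ethyl-5-methyl-1-phenylnona-2,4,6-trien-1-ol
Conditions: Pd(dppf)Cl2 (cat.), K3PO4, THF/H2O, rt → 40 °C, degassed, dark
Reagents that add atoms: none
Why: Suzuki–Miyaura coupling (zerovalent palladium formed in situ) joins C8 to C7 with retention at both alkenyl partners, tolerates the free alcohol and runs near room temperature, below the threshold for 6π-electrocyclization of the (Z)-triene.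

Step 6
Reactants: 14 pent-3-ynoic acid
Product: 16 2-ethylpent-3-ynoic acid (racemic), via dilithium enediolate 15 (not isolated)
Conditions: LiN(iPr)2 (2.2 equiv), THF/HMPA, −78 → 0 °C; EtI, −78 °C → rt; dilute HCl
Reagents that add atoms: iodoethane CCI
Why: Alkylation of the dianion (enediolate) of a β,γ-unsaturated acid occurs at the α-carbon, and the carboxylate product is not acidic enough to isomerize to the allene; the racemic α-centre is irrelevant because it is planarized in step 8.

Step 7
Reactants: 13 (1S,2Z,4Z,6E)-3-ethyl-5-methyl-1-phenylnona-2,4,6-trien-1-ol; 16 2-ethylpent-3-ynoic acid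
Product: 17 (1S,2Z,4Z,6E)-3-ethyl-5-methyl-1-phenylnona-2,4,6-trien-1-yl 2-ethylpent-3-ynoate (epimers at the acyl α-carbon)
Conditions: DCC, DMAP (cat.), CH2Cl2, 0 °C
Reagents that add atoms: none
Why: Steglich esterification acylates the secondary alcohol with retention under neutral conditions that spare the ionization-prone trienyl carbinol; an epimer mixture at the acyl α-carbon is expected and is harmless (any allenoate tautomer would give the same enolate in step 8).

Step 8
Reactants: 17 (1S,2Z,4Z,6E)-3-ethyl-5-methyl-1-phenylnona-2,4,6-trien-1-yl 2-ethylpent-3-ynoate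
Product: 21 (2S,3S,4Z,6E)-2,3-diethyl-5-methyl-3-[(E)-2-phenylethenyl]-2-(prop-1-yn-1-yl)nona-4,6-dienoic acid, via lithium enolate 18 (not isolated), via silyl ketene acetal 19 (not isolated), via trimethylsilyl ester 20 (not isolated)
Conditions: LiN(iPr)2, Me3SiCl/Et3N, THF, −78 °C → rt (40 °C if needed); then 1 M HCl
Reagents that add atoms: none
Why: Ireland–Claisen rearrangement: kinetic deprotonation through the cyclic lithium amide transition state should place the larger ethyl group syn to the allyloxy oxygen (propynyl syn to OSiMe3), and the chair transition state with phenyl pseudo-equatorial (enforced by allylic 1,3-strain against the cis dienyl group) forms C8–C9 on one face, so the carbinol chirality is transferred to C8 (S) and C9 (S) and the (E)-styryl group is released.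

Step 9
Reactants: 21 (2S,3S,4Z,6E)-2,3-diethyl-5-methyl-3-[(E)-2-phenylethenyl]-2-(prop-1-yn-1-yl)nona-4,6-dienoic acid
Product: 22 2-(trimethylsilyl)ethyl (2S,3S,4Z,6E)-2,3-diethyl-5-methyl-3-[(E)-2-phenylethenyl]-2-(prop-1-yn-1-yl)nona-4,6-dienoate
Conditions: Me3SiCH2CH2OH, PPh3, DIAD, THF, 0 °C → rt
Reagents that add atoms: 2-(trimethylsilyl)ethanol C[Si](C)(C)CCO
Why: Mitsunobu esterification, in which the hindered carboxylate is the nucleophile at the primary carbon of the activated alcohol so that the shielded acyl carbon need not be attacked; the ester is stable to the following steps and removable without acid.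

Step 10
Reactants: 22 2-(trimethylsilyl)ethyl (2S,3S,4Z,6E)-2,3-diethyl-5-methyl-3-[(E)-2-phenylethenyl]-2-(prop-1-yn-1-yl)nona-4,6-dienoate
Product: 24 2-(trimethylsilyl)ethyl (1S,4S,5S,7aR)-1,4,5-triethyl-3,7-dimethyl-2-oxo-5-[(E)-2-phenylethenyl]-2,4,5,7a-tetrahydro-1H-indene-4-carboxylate, via hexacarbonyldicobalt alkyne complex 23 (not isolated)
Conditions: Co2(CO)8, CH2Cl2, rt; then NMO, CH2Cl2, 0 °C → rt
Reagents that add atoms: carbon monoxide (from Co2(CO)8) [C-]#[O+]
Why: Co2(CO)8 binds alkyne C3≡C4 as its hexacarbonyldicobalt complex 23; amine-oxide removal of one CO lets alkene C5=C1 coordinate and insert into the Co–C4 bond, and CO insertion followed by reductive elimination delivers the cyclopentenone, the closest known type being the cobalt-mediated intramolecular Pauson–Khand reaction of 1,7-enynes. Ring B closes by 6-exo insertion (bond C4–C5) across the tether C9–C8–C7=C6, and ring A closes in the same event as the [2+2+1] sum of C3≡C4, C5=C1 and CO (bonds C1–C2 and C2–C3). C1 is set relative to C5 by suprafacial addition across the (E)-alkene, so H1 and H5 end up trans. C5 is set relative to C8 and C9 by the half-chair of the forming ring B, in which C1 sits pseudo-equatorial and the flat ester, not the C9 ethyl group, is expected to take the position eclipsing the developing C3=C4–CH3 unit, which puts H5 on the face of the C9 ethyl group; this preference is expected to be moderate. The step needs the distal diene alkene to react in preference to every other π-bond and needs this facial preference: the two quaternary carbons and the cis C6=C7 bond fold alkyne and alkene together (gem-disubstitution effect), the styryl group and C6=C7 could only close four-membered rings, and a minor C5/C1 isomer remains correctable because C5 is γ and C1 α to the enone.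

Step 11
Reactants: 24 2-(trimethylsilyl)ethyl (1S,4S,5S,7aR)-1,4,5-triethyl-3,7-dimethyl-2-oxo-5-[(E)-2-phenylethenyl]-2,4,5,7a-tetrahydro-1H-indene-4-carboxylate
Product: 26 2-(trimethylsilyl)ethyl (1S,3aR,4R,5S,7aR)-1,4,5-triethyl-3,7-dimethyl-2-oxo-5-[(E)-2-phenylethenyl]-2,3,3a,4,5,7a-hexahydro-1H-indene-4-carboxylate as a C3-epimer mixture, via lithium enolate 25 (not isolated)
Conditions: Li (2.1 equiv, added as a titrated NH3 solution), NH3/THF, −78 °C; NH4Cl
Reagents that add atoms: none
Why: Dissolving-metal conjugate reduction (Birch-type): two electrons enter the enone, the most easily reduced group, and ammonia protonates the C4 carbanion to give the more stable trans ring fusion (H4 anti to H5); the measured amount of lithium and the absence of an added alcohol should leave the styrene, which has a more negative reduction potential, and the ester untouched.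

Step 12
Reactants: 26 C3-epimer mixture of the trans-fused keto ester
Product: 27 2-(trimethylsilyl)ethyl (1S,3S,3aR,4R,5S,7aR)-1,4,5-triethyl-3,7-dimethyl-2-oxo-5-[(E)-2-phenylethenyl]-2,3,3a,4,5,7a-hexahydro-1H-indene-4-carboxylate
Conditions: NaOMe (0.2 equiv), MeOH/THF, rt
Reagents that add atoms: none
Why: Thermodynamic epimerization through the enolate: C3 (and, if needed, C1) settle with methyl and ethyl pseudo-equatorial, each trans to the neighbouring ring-B bond, which is the target configuration (3S, 1S); the hindered ester should not transesterify.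

Step 13
Reactants: 27 2-(trimethylsilyl)ethyl (1S,3S,3aR,4R,5S,7aR)-1,4,5-triethyl-3,7-dimethyl-2-oxo-5-[(E)-2-phenylethenyl]-2,3,3a,4,5,7a-hexahydro-1H-indene-4-carboxylate
Product: 28 (1S,3S,3aR,4R,5S,7aR)-1,4,5-triethyl-3,7-dimethyl-2-oxo-5-[(E)-2-phenylethenyl]-2,3,3a,4,5,7a-hexahydro-1H-indene-4-carboxylic acid (CNP0302656.1)
Conditions: Bu4NF, DMF, rt; cold dilute HCl work-up
Reagents that add atoms: none
Why: Fluoride-induced fragmentation of the 2-(trimethylsilyl)ethyl ester (attack at silicon, loss of ethene) frees the carboxylate regardless of steric shielding and avoids strong acid, which could lactonize the acid onto C6=C7 or the styrene.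

**Compound list**

1 | propyne | CC#C | starting material
2 | (Z)-(2-bromoprop-1-enyl)dibromoborane | C/C(Br)=C/B(Br)Br | intermediate (not isolated)
3 | (Z)-2-(2-bromoprop-1-en-1-yl)-4,4,5,5-tetramethyl-1,3,2-dioxaborolane | C/C(Br)=C/B1OC(C)(C)C(C)(C)O1 | intermediate
4 | but-1-yne | CCC#C | starting material
5 | (E)-but-1-enyl(chloro)bis(cyclopentadienyl)zirconium | CC/C=C/[Zr](Cl)(C1C=CC=C1)C1C=CC=C1 | intermediate (not isolated)
6 | (E)-but-1-enylzinc bromide | CC/C=C/[Zn]Br | intermediate (not isolated)
7 | 4,4,5,5-tetramethyl-2-[(1Z,3E)-2-methylhexa-1,3-dien-1-yl]-1,3,2-dioxaborolane | CC/C=C/C(C)=C\B1OC(C)(C)C(C)(C)O1 | intermediate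
8 | benzaldehyde | O=Cc1ccccc1 | starting material
9 | ethyl(but-1-ynyl)zinc | CCC#C[Zn]CC | intermediate (not isolated)
10 | (R)-1-phenylpent-2-yn-1-ol | CCC#C[C@H](O)c1ccccc1 | intermediate
11 | sodium salt of the cyclic alkenylalanate (aluminium on the ethyl-bearing carbon and on the carbinol oxygen, two 2-methoxyethoxy ligands) | CCC1=C[C@@H](c2ccccc2)O[Al-]1(OCCOC)OCCOC.[Na+] | intermediate (not isolated)
12 | (1S,2Z)-3-iodo-1-phenylpent-2-en-1-ol | CC/C(I)=C/[C@H](O)c1ccccc1 | intermediate
13 | (1S,2Z,4Z,6E)-3-ethyl-5-methyl-1-phenylnona-2,4,6-trien-1-ol | CC/C(/C=C(C)\C=C\CC)=C/[C@H](O)c1ccccc1 | intermediate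
14 | pent-3-ynoic acid | CC#CCC(=O)O | starting material
15 | dilithium enediolate of pent-3-ynoic acid | CC#CC=C(O[Li])O[Li] | intermediate (not isolated)
16 | 2-ethylpent-3-ynoic acid (racemic) | CCC(C#CC)C(=O)O | intermediate
17 | (1S,2Z,4Z,6E)-3-ethyl-5-methyl-1-phenylnona-2,4,6-trien-1-yl 2-ethylpent-3-ynoate (epimers at the acyl α-carbon) | CC/C(/C=C(C)\C=C\CC)=C/[C@H](OC(=O)C(CC)C#CC)c1ccccc1 | intermediate
18 | lithium enolate of 17 (propynyl syn to OLi) | [Li]O/C(O[C@@H](/C=C(/CC)\C=C(C)/C=C/CC)c1ccccc1)=C(/CC)C#CC | intermediate (not isolated)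
19 | trimethylsilyl ketene acetal of 17 (propynyl syn to OSiMe3) | C[Si](C)(C)O/C(O[C@@H](/C=C(/CC)\C=C(C)/C=C/CC)c1ccccc1)=C(/CC)C#CC | intermediate (not isolated)
20 | trimethylsilyl ester of acid 21 | CC#C[C@@](CC)(C(=O)O[Si](C)(C)C)[C@@](CC)(/C=C/c1ccccc1)/C=C(C)\C=C\CC | intermediate (not isolated)
21 | (2S,3S,4Z,6E)-2,3-diethyl-5-methyl-3-[(E)-2-phenylethenyl]-2-(prop-1-yn-1-yl)nona-4,6-dienoic acid | CC#C[C@@](CC)(C(=O)O)[C@@](CC)(/C=C/c1ccccc1)/C=C(C)\C=C\CC | intermediate
22 | 2-(trimethylsilyl)ethyl (2S,3S,4Z,6E)-2,3-diethyl-5-methyl-3-[(E)-2-phenylethenyl]-2-(prop-1-yn-1-yl)nona-4,6-dienoate (precursor of the key step) | CC#C[C@@](CC)(C(=O)OCC[Si](C)(C)C)[C@@](CC)(/C=C/c1ccccc1)/C=C(C)\C=C\CC | intermediate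
23 | hexacarbonyldicobalt complex of the C3≡C4 alkyne of 22 | CC12[Co]3(=C=O)(=C=O)(=C=O)[Co]1(=C=O)(=C=O)(=C=O)C23[C@@](CC)(C(=O)OCC[Si](C)(C)C)[C@@](CC)(/C=C/c1ccccc1)/C=C(C)\C=C\CC | intermediate (not isolated)
24 | 2-(trimethylsilyl)ethyl (1S,4S,5S,7aR)-1,4,5-triethyl-3,7-dimethyl-2-oxo-5-[(E)-2-phenylethenyl]-2,4,5,7a-tetrahydro-1H-indene-4-carboxylate (product of the key step) | CC[C@@H]1C(=O)C(C)=C2[C@H]1C(C)=C[C@@](/C=C/c1ccccc1)(CC)[C@]2(CC)C(=O)OCC[Si](C)(C)C | intermediate
25 | lithium C2=C3 enolate of the trans-fused keto ester | CC[C@@H]1C(O[Li])=C(C)[C@H]2[C@H]1C(C)=C[C@@](/C=C/c1ccccc1)(CC)[C@]2(CC)C(=O)OCC[Si](C)(C)C | intermediate (not isolated)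
26 | 2-(trimethylsilyl)ethyl (1S,3aR,4R,5S,7aR)-1,4,5-triethyl-3,7-dimethyl-2-oxo-5-[(E)-2-phenylethenyl]-2,3,3a,4,5,7a-hexahydro-1H-indene-4-carboxylate, C3-epimer mixture | CC[C@@H]1C(=O)C(C)[C@H]2[C@H]1C(C)=C[C@@](/C=C/c1ccccc1)(CC)[C@]2(CC)C(=O)OCC[Si](C)(C)C | intermediate
27 | 2-(trimethylsilyl)ethyl (1S,3S,3aR,4R,5S,7aR)-1,4,5-triethyl-3,7-dimethyl-2-oxo-5-[(E)-2-phenylethenyl]-2,3,3a,4,5,7a-hexahydro-1H-indene-4-carboxylate | CC[C@@H]1C(=O)[C@@H](C)[C@H]2[C@H]1C(C)=C[C@@](/C=C/c1ccccc1)(CC)[C@]2(CC)C(=O)OCC[Si](C)(C)C | intermediate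
28 | (1S,3S,3aR,4R,5S,7aR)-1,4,5-triethyl-3,7-dimethyl-2-oxo-5-[(E)-2-phenylethenyl]-2,3,3a,4,5,7a-hexahydro-1H-indene-4-carboxylic acid | CC[C@@H]1C(=O)[C@@H](C)[C@H]2[C@H]1C(C)=C[C@@](/C=C/c1ccccc1)(CC)[C@]2(CC)C(=O)O | target

**Step count and risks**

Total steps: 13. Longest linear sequence: 10 steps (8 → 28 through steps 3, 4, 5, 7, 8, 9, 10, 11, 12, 13).

Steps most likely to fail:

1. Step 8 (Ireland–Claisen). What may go wrong: enolization that does not discriminate ethyl from propynyl, or equilibration of the lithium enolate through its allenyl form, would erode the ketene acetal geometry and with it the C9 configuration. Ionization of the trienyl ester, or slow bond formation between two fully substituted carbons, would lower conversion. Fallback (sets out from 8 and 4, comes back at 21): the complementary pairing is used, namely enolization with LiN(iPr)2 in THF/HMPA, which favours the ketene acetal with ethyl syn to OSiMe3, combined with an allyl partner of opposite alkene geometry and opposite carbinol configuration. Alkynylation of 8 with 4 as in step 3 but with (R)-BINOL should give (S)-1-phenylpent-2-yn-1-ol F1. Syn hydrozirconation with excess Cp2Zr(H)Cl (zirconium on the ethyl-bearing carbon) and iodinolysis should give (1R,2E)-3-iodo-1-phenylpent-2-en-1-ol F2. Suzuki–Miyaura coupling with 7 as in step 5 should give (1R,2E,4Z,6E)-3-ethyl-5-methyl-1-phenylnona-2,4,6-trien-1-ol F3. Esterification with 16 as in step 7 should give (1R,2E,4Z,6E)-3-ethyl-5-methyl-1-phenylnona-2,4,6-trien-1-yl 2-ethylpent-3-ynoate F4. Its trimethylsilyl ketene acetal with ethyl syn to OSiMe3 F5 should rearrange through the chair with the dienyl group pseudo-equatorial and, via 20, give the same acid 21.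

2. Step 10 (Pauson–Khand). What may go wrong: slow cyclization of a 1,7-enyne onto a conjugated 1,2-disubstituted alkene, leading to decomplexation or diene isomerization, and insufficient facial selection at C5. Fallback (sets out from 22, comes back at 24): the carbonylative [2+2+1] cycloaddition is run with catalytic [RhCl(CO)2]2 under CO (1 atm) in 1,2-dichloroethane at 60–80 °C. This proceeds by oxidative cyclization at a single rhodium centre, a manifold in which 1,3-dienes are privileged alkene partners, and it makes the same bonds and rings. No new compound is involved; a minor C5/C1 isomer would be removed by chromatography or equilibrated with base.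

3. Step 11 (dissolving-metal reduction). What may go wrong: electron transfer into the styrene once the enone is consumed (over-reduction to the phenethyl side chain), or protonation of C4 to the cis-fused isomer. Fallback (sets out from 24, comes back at 26): the outer-sphere solvated-electron reduction is replaced by an inner-sphere one with SmI2/HMPA/t-BuOH in THF at −78 → 0 °C. Here the electron is delivered to the samarium-bound carbonyl, a non-coordinating styrene is not engaged, and the C4 carbanion is again protonated under thermodynamic control. No new compound is involved, and step 12 follows unchanged.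

Further compounds
F1 | step 8 | (S)-1-phenylpent-2-yn-1-ol | CCC#C[C@@H](O)c1ccccc1
F2 | step 8 | (1R,2E)-3-iodo-1-phenylpent-2-en-1-ol | CC/C(I)=C\[C@@H](O)c1ccccc1
F3 | step 8 | (1R,2E,4Z,6E)-3-ethyl-5-methyl-1-phenylnona-2,4,6-trien-1-ol | CC/C(/C=C(C)\C=C\CC)=C\[C@@H](O)c1ccccc1
F4 | step 8 | (1R,2E,4Z,6E)-3-ethyl-5-methyl-1-phenylnona-2,4,6-trien-1-yl 2-ethylpent-3-ynoate | CC/C(/C=C(C)\C=C\CC)=C\[C@@H](OC(=O)C(CC)C#CC)c1ccccc1
F5 | step 8 | trimethylsilyl ketene acetal of F4 (ethyl syn to OSiMe3) | C[Si](C)(C)O/C(O[C@H](/C=C(\CC)/C=C(C)\C=C\CC)c1ccccc1)=C(\CC)C#CC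
F0 | step 10 | none | none
F0 | step 11 | none | none
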